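**Plan**

- Retrosynthesis: the C3 hydroxyl is masked as a benzyl ether, and the benzene ring is cut at C3–C4 and C1–C6. Ring carbons C1 (ester), C2 (OH) and C3 (OH) are carbons 2, 3 and 4 of a 4-oxygenated acetoacetate; the unsubstituted C4–C5–C6 is a malonaldehyde unit.
- The fatty 4-(benzyloxy)acetoacetate is cut at its ester C–O bond and at C2–C3 (acylketene from an acyl Meldrum's acid). The iso-C18 alcohol is cut at C12–C13 into a C12 and a C6 bromide.
- Forward: the side chain is joined first (step 1), the keto ester is assembled on it (steps 2 and 3) and silylated twice (steps 4 and 5). The benzene ring, the only ring, arises in step 6 by formal [3+3] cyclocondensation, and hydrogenolysis ends the route (step 7).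
- Stereochemistry: the target has no stereocentre and no stereogenic double bond, so nothing has to be set.

Key step: step 6

Remark on the chemistry: the enol ether double bonds made in steps 4 and 5 and the two sp3 centres that appear transiently in step 6 are not controlled. All are erased on aromatisation, so these compounds are written without stereodescriptors.

**Route**

Step 1
Reactants: 1 1-bromo-4-methylpentane; 2 12-bromododecan-1-ol
Product: 6 16-methylheptadecan-1-ol, via 4-methylpentylmagnesium bromide 3 (not isolated), via bromomagnesium 12-bromododecan-1-olate 4 (not isolated), via bromomagnesium 16-methylheptadecan-1-olate 5 (not isolated)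
Conditions: 1 (2.6 equiv), Mg turnings, THF, reflux; added to 2 in THF, −20 °C; Li2CuCl4 (0.05 equiv), −20 °C → rt; aq NH4Cl
Reagents that add atoms: none
Why: Kochi-type copper-catalysed sp3–sp3 cross-coupling, in which the first equivalent of 3 only deprotonates the hydroxyl and the organocuprate formed from Li2CuCl4 then displaces the unhindered primary bromide of 4, a reaction well established for ω-bromoalkanols; work-up protonates 5.

Step 2
Reactants: 7 Meldrum's acid (2,2-dimethyl-1,3-dioxane-4,6-dione); 8 benzyloxyacetyl chloride
Product: 9 5-[2-(benzyloxy)-1-hydroxyethylidene]-2,2-dimethyl-1,3-dioxane-4,6-dione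
Conditions: pyridine (2.2 equiv), CH2Cl2, 0 °C → rt; 1 M HCl wash; used crude
Reagents that add atoms: none
Why: C-acylation of Meldrum's acid (first stage of the Oikawa–Yonemitsu β-keto ester synthesis): pyridine deprotonates the highly acidic C5–H and the enolate is acylated on carbon to give the stable enol-form acyl Meldrum's acid, the benzyl ether being inert.

Step 3
Reactants: 9 5-[2-(benzyloxy)-1-hydroxyethylidene]-2,2-dimethyl-1,3-dioxane-4,6-dione; 6 16-methylheptadecan-1-ol
Product: 11 16-methylheptadecyl 4-(benzyloxy)-3-oxobutanoate, via (benzyloxyacetyl)ketene 10 (not isolated)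
Conditions: 9 (1.3 equiv), toluene, 110 °C
Reagents that add atoms: none
Why: Thermolysis of the acyl Meldrum's acid expels acetone and CO2 to give acylketene 10, which the primary alcohol captures at the ketene carbon (acylketene alcoholysis) under neutral conditions that spare the benzyl ether.

Step 4
Reactants: 11 16-methylheptadecyl 4-(benzyloxy)-3-oxobutanoate
Product: 12 16-methylheptadecyl 4-(benzyloxy)-3-(trimethylsilyloxy)but-2-enoate
Conditions: Me3SiCl (1.8 equiv), Et3N (1.6 equiv), toluene, 20 °C, 72 h; filtered under argon, concentrated
Reagents that add atoms: chlorotrimethylsilane, C[Si](C)(C)Cl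
Why: O-silylation of the β-keto ester enol (silyl enol ether formation) gives the conjugated 3-silyloxy enoate, because under these mild conditions enolisation occurs only toward the doubly activated C2; ester and benzyl ether are untouched.

Step 5
Reactants: 12 16-methylheptadecyl 4-(benzyloxy)-3-(trimethylsilyloxy)but-2-enoate
Product: 14 4-(benzyloxy)-1-(16-methylheptadecyloxy)-1,3-bis(trimethylsilyloxy)buta-1,3-diene, via lithium dienolate 13 (not isolated)
Conditions: LiN(iPr)2 (1.5 equiv, commercial solution), THF, −78 °C; Me3SiCl (1.8 equiv), −78 → 20 °C; pentane, filtered under argon; used crude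
Reagents that add atoms: chlorotrimethylsilane, C[Si](C)(C)Cl
Why: γ-Deprotonation of the 3-silyloxy enoate at the benzyloxy-bearing C4 by the hindered amide base gives the extended lithium dienolate 13, which the hard silyl chloride traps on the ester oxygen (the standard second stage in the preparation of Chan-type 1,3-bis(silyloxy)dienes); the low temperature prevents attack on the ester.

Step 6
Reactants: 14 4-(benzyloxy)-1-(16-methylheptadecyloxy)-1,3-bis(trimethylsilyloxy)buta-1,3-diene; 15 1,1,3,3-tetramethoxypropane
Product: 18 16-methylheptadecyl 3-(benzyloxy)-2-hydroxybenzoate, via open-chain silyloxyheptenoate adduct 16 (not isolated), via dimethoxy-oxocyclohexanecarboxylate 17 (not isolated)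
Conditions: 15 (1.3 equiv), Me3SiOSO2CF3 (TMSOTf, 0.2 equiv), CH2Cl2, −78 → 20 °C; then 10% aq HCl, 20 °C
Reagents that add atoms: none
Why: TMSOTf ionises one acetal of 15 to an oxocarbenium ion, which the terminal, benzyloxy-bearing C4 of the diene attacks in a vinylogous Mukaiyama-type addition (aromatic bond C3–C4) to give 16 with release of MeOSiMe3 and of the catalyst; ionisation of the second acetal and attack by C2 of the remaining silyl enol ether forms aromatic bond C1–C6 and gives 17. The closest known reaction type is the Chan-type formal [3+3] cyclocondensation of 1,3-bis(silyloxy)buta-1,3-dienes with malonaldehyde acetals and related 1,3-dielectrophiles to give salicylates, which is also known for 4-alkoxy-substituted dienes. The benzene ring closes in a 6-(enolendo)-exo-trig mode with respect to the silyl enol ether of 16 (6-(enolexo)-exo-trig if its silyl ketene acetal tautomer reacts), and both modes are favoured. No stereocentre survives, since the two transient sp3 centres and both enol ether geometries are erased when 17 loses two molecules of methanol by β-elimination and the resulting cyclohexadienone tautomerises to the hydrogen-bonded phenol. The step needs only the 1,2,3-pattern and attack at carbon instead of oxygen: the pattern is fixed by the diene, whose C2, C3 and C4 carry the ester and both oxygens, while the three-carbon dielectrophile is symmetrical, so either order of bond formation leads to the same arene, and silyl enol ether carbons react with oxocarbenium ions at carbon. A catalytic Lewis acid at low temperature should leave the benzyl ether and the fatty ester intact.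

Step 7
Reactants: 18 16-methylheptadecyl 3-(benzyloxy)-2-hydroxybenzoate
Product: 19 gentiside D (16-methylheptadecyl 2,3-dihydroxybenzoate)
Conditions: H2 (1 atm), 10% Pd/C, EtOAc, rt
Reagents that add atoms: none
Why: Heterogeneous hydrogenolysis of the benzyl aryl ether over palladium metal frees the C3 phenol and releases toluene, while the ester, the arene and the saturated chain are inert under one atmosphere of hydrogen.

**Compound list**

1 | 1-bromo-4-methylpentane | CC(C)CCCBr | starting material
2 | 12-bromododecan-1-ol | OCCCCCCCCCCCCBr | starting material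
3 | 4-methylpentylmagnesium bromide | CC(C)CCC[Mg]Br | intermediate
4 | bromomagnesium 12-bromododecan-1-olate | Br[Mg]OCCCCCCCCCCCCBr | intermediate
5 | bromomagnesium 16-methylheptadecan-1-olate | CC(C)CCCCCCCCCCCCCCCO[Mg]Br | intermediate
6 | 16-methylheptadecan-1-ol | CC(C)CCCCCCCCCCCCCCCO | intermediate
7 | Meldrum's acid (2,2-dimethyl-1,3-dioxane-4,6-dione) | CC1(C)OC(=O)CC(=O)O1 | starting material
8 | benzyloxyacetyl chloride | O=C(Cl)COCc1ccccc1 | starting material
9 | 5-[2-(benzyloxy)-1-hydroxyethylidene]-2,2-dimethyl-1,3-dioxane-4,6-dione | CC1(C)OC(=O)C(=C(O)COCc2ccccc2)C(=O)O1 | intermediate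
10 | (benzyloxyacetyl)ketene, 4-(benzyloxy)-3-oxobut-1-en-1-one | O=C=CC(=O)COCc1ccccc1 | intermediate
11 | 16-methylheptadecyl 4-(benzyloxy)-3-oxobutanoate | CC(C)CCCCCCCCCCCCCCCOC(=O)CC(=O)COCc1ccccc1 | intermediate
12 | 16-methylheptadecyl 4-(benzyloxy)-3-(trimethylsilyloxy)but-2-enoate (geometry not controlled) | CC(C)CCCCCCCCCCCCCCCOC(=O)C=C(O[Si](C)(C)C)COCc1ccccc1 | intermediate
13 | lithium 4-(benzyloxy)-1-(16-methylheptadecyloxy)-3-(trimethylsilyloxy)buta-1,3-dien-1-olate (geometry not controlled) | CC(C)CCCCCCCCCCCCCCCOC(O[Li])=CC(O[Si](C)(C)C)=COCc1ccccc1 | intermediate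
14 | 4-(benzyloxy)-1-(16-methylheptadecyloxy)-1,3-bis(trimethylsilyloxy)buta-1,3-diene (geometry not controlled) | CC(C)CCCCCCCCCCCCCCCOC(O[Si](C)(C)C)=CC(O[Si](C)(C)C)=COCc1ccccc1 | intermediate
15 | 1,1,3,3-tetramethoxypropane | COC(OC)CC(OC)OC | starting material
16 | 16-methylheptadecyl 4-(benzyloxy)-5,7,7-trimethoxy-3-(trimethylsilyloxy)hept-2-enoate (mixture of isomers) | CC(C)CCCCCCCCCCCCCCCOC(=O)C=C(O[Si](C)(C)C)C(OCc1ccccc1)C(OC)CC(OC)OC | intermediate
17 | 16-methylheptadecyl 3-(benzyloxy)-4,6-dimethoxy-2-oxocyclohexane-1-carboxylate (mixture of isomers) | CC(C)CCCCCCCCCCCCCCCOC(=O)C1C(OC)CC(OC)C(OCc2ccccc2)C1=O | intermediate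
18 | 16-methylheptadecyl 3-(benzyloxy)-2-hydroxybenzoate | CC(C)CCCCCCCCCCCCCCCOC(=O)c1cccc(OCc2ccccc2)c1O | intermediate
19 | gentiside D, 16-methylheptadecyl 2,3-dihydroxybenzoate | CC(C)CCCCCCCCCCCCCCCOC(=O)c1cccc(O)c1O | target

**Count**

Total steps: 7. Longest linear sequence: 6 steps (from 2 through steps 1, 3, 4, 5, 6 and 7; equally from 7 and 8 through steps 2 to 7).

**Steps most likely to fail**

Step 6. Protodesilylation of the crude, undistillable fatty diene and self-condensation of the ionised acetal may outrun the two C–C bond formations, or aromatisation may stall at partly eliminated methoxy intermediates. The fallback keeps the same ring construction but runs it on the methyl ester, where the diene should be distillable and usable in excess, and attaches the fatty alcohol afterwards. It sets out from 9 (and uses 6 at the end) and comes back at 18.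
- Methanolysis of 9 (MeOH, toluene, reflux, through acylketene 10) should give methyl 4-(benzyloxy)-3-oxobutanoate F1.
- Me3SiCl/Et3N should convert it into methyl 4-(benzyloxy)-3-(trimethylsilyloxy)but-2-enoate F2.
- LiN(iPr)2 at −78 °C should give lithium 4-(benzyloxy)-1-methoxy-3-(trimethylsilyloxy)buta-1,3-dien-1-olate F3, which Me3SiCl traps as 4-(benzyloxy)-1-methoxy-1,3-bis(trimethylsilyloxy)buta-1,3-diene F4.
- Cyclocondensation of this diene with 15 under catalytic TMSOTf should pass through methyl 4-(benzyloxy)-5,7,7-trimethoxy-3-(trimethylsilyloxy)hept-2-enoate F5 and methyl 3-(benzyloxy)-4,6-dimethoxy-2-oxocyclohexane-1-carboxylate F6 to methyl 3-(benzyloxy)-2-hydroxybenzoate F7.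
- Saponification (LiOH, THF/MeOH/H2O, 60 °C; then HCl) should give 3-(benzyloxy)-2-hydroxybenzoic acid F8.
- Mitsunobu esterification of this acid with 6 (PPh3, diisopropyl azodicarboxylate, THF, 0 °C → rt), selective for the carboxylic acid over the hydrogen-bonded phenol, should give 18.

Step 5. γ-Deprotonation at the benzyloxy-bearing carbon may be incomplete, the lithium dienolate may be silylated on carbon, or the product may hydrolyse during salt removal. The fallback drops the strong base and the lithium dienolate: keto ester 11 is silylated twice in one operation by soft enolisation (TMSOTf 2.2 equiv, Et3N 2.5 equiv, Et2O, 0 °C → rt). This passes through 12 in the flask, and the ammonium triflate separates as a lower layer, so no filtration is needed. It sets out from 11, comes back at 14, and makes no compound that the compound list lacks (F0).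

Step 1. The bromomagnesium alkoxide may precipitate at low temperature, so that homocoupling of the Grignard reagent and reduction of the bromide overtake the cross-coupling. The fallback forms the same C12–C13 bond as an alkene and then saturates it. It sets out from 2 and comes back at 6.
- Heating 2 with PPh3 (MeCN, reflux) should give (12-hydroxydodecyl)triphenylphosphonium bromide F9.
- NaN(SiMe3)2 (2.1 equiv, THF, −78 → 0 °C) should generate sodium 12-(triphenylphosphoranylidene)dodecan-1-olate F10.
- Wittig olefination of this ylide with commercial 4-methylpentanal should give 16-methylheptadec-12-en-1-ol F11 (mainly Z expected, geometry immaterial).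
- Hydrogenation (H2, 10% Pd/C, EtOAc) should give 6.

**Further compounds**

F1 | step 6 | methyl 4-(benzyloxy)-3-oxobutanoate | COC(=O)CC(=O)COCc1ccccc1
F2 | step 6 | methyl 4-(benzyloxy)-3-(trimethylsilyloxy)but-2-enoate | COC(=O)C=C(O[Si](C)(C)C)COCc1ccccc1
F3 | step 6 | lithium 4-(benzyloxy)-1-methoxy-3-(trimethylsilyloxy)buta-1,3-dien-1-olate | COC(O[Li])=CC(O[Si](C)(C)C)=COCc1ccccc1
F4 | step 6 | 4-(benzyloxy)-1-methoxy-1,3-bis(trimethylsilyloxy)buta-1,3-diene | COC(O[Si](C)(C)C)=CC(O[Si](C)(C)C)=COCc1ccccc1
F5 | step 6 | methyl 4-(benzyloxy)-5,7,7-trimethoxy-3-(trimethylsilyloxy)hept-2-enoate | COC(=O)C=C(O[Si](C)(C)C)C(OCc1ccccc1)C(OC)CC(OC)OC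
F6 | step 6 | methyl 3-(benzyloxy)-4,6-dimethoxy-2-oxocyclohexane-1-carboxylate | COC(=O)C1C(OC)CC(OC)C(OCc2ccccc2)C1=O
F7 | step 6 | methyl 3-(benzyloxy)-2-hydroxybenzoate | COC(=O)c1cccc(OCc2ccccc2)c1O
F8 | step 6 | 3-(benzyloxy)-2-hydroxybenzoic acid | OC(=O)c1cccc(OCc2ccccc2)c1O
F0 | step 5 | none | none
F9 | step 1 | (12-hydroxydodecyl)triphenylphosphonium bromide | OCCCCCCCCCCCC[P+](c1ccccc1)(c1ccccc1)c1ccccc1.[Br-]
F10 | step 1 | sodium 12-(triphenylphosphoranylidene)dodecan-1-olate | [Na+].[O-]CCCCCCCCCCCC=P(c1ccccc1)(c1ccccc1)c1ccccc1
F11 | step 1 | 16-methylheptadec-12-en-1-ol | CC(C)CCC=CCCCCCCCCCCCO
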